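**Retrosynthetic overview**
1. Target ⇐ deallylation of its allyl ester ⇐ carboxylate opening (C–O bond) of a spiro-epoxide at its CH2: acyl-half acid + cis-fused ε-lactone spiro-epoxide.
2. Acyl-half acid ⇐ the same lactone epoxide: saponification, then photocatalytic decarboxylative epoxide opening (ring C=C and CH2OH made, one carbon lost as CO2).
3. ε-Lactone ⇐ cis acid–aldehyde + allyl 2-phosphonoacrylate (tandem oxa-Michael/HWE); acid–aldehyde ⇐ oxidative cleavage of a methylenecyclobutane; quaternary carbinol ⇐ Corey–Chaykovsky epoxidation.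
4. Cyclobutane ⇐ [2+2] photocycloaddition of (S)-cryptone (sole source of chirality) with allene; ring order: cyclohexane (bought) → cyclobutane (temporary) → oxirane → ε-lactone; the cyclohexene of the acyl half arises from the same ring by decarboxylation.

Assumption: (S)-cryptone is bought as the single enantiomer; carbinol and lactol centers that are destroyed later are carried as epimer mixtures.

**Step 1**
Reactants: 1 (S)-cryptone; 2 allene
Product: 3 cis-fused 5-isopropyl-8-methylidenebicyclo[4.2.0]octan-2-one (four-membered ring anti to the isopropyl group)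
Conditions: hν (350 nm, Pyrex), 2 (10 equiv), THF, −78 °C; filtration through basic Al2O3
Reagents that add atoms: none
Why: Enone–allene [2+2] photocycloaddition through the triplet enone, in which the sp carbon of allene bonds to the α-carbon (head-to-head) and the necessarily cis-fused four-membered ring is built on the face anti to the C4 isopropyl group, so both new ring-fusion stereocenters are set by the stereocenter of 1.

**Step 2**
Reactants: 3 cis-fused 5-isopropyl-8-methylidenebicyclo[4.2.0]octan-2-one
Product: 4 5-isopropyl-8-methylidenespiro[bicyclo[4.2.0]octane-2,2'-oxirane] (epoxide O cis to C8; epoxide CH2 on the isopropyl face)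
Conditions: Me3SI (1.3 equiv), n-BuLi (1.2 equiv), THF, −10 °C → rt
Reagents that add atoms: trimethylsulfonium iodide, C[S+](C)C.[I-]
Why: Corey–Chaykovsky epoxidation in which the irreversible addition of the sulfonium ylide takes place on the convex face of the cis-fused bicycle (anti to C8), so the CH2 group ends up trans and the oxygen cis to the four-membered ring, which sets the quaternary carbinol center.

**Step 3**
Reactants: 4 5-isopropyl-8-methylidenespiro[bicyclo[4.2.0]octane-2,2'-oxirane]
Product: 5 5-isopropyl-8-methylidenespiro[bicyclo[4.2.0]octane-2,2'-oxiran]-7-ol (C7 epimers)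
Conditions: SeO2 (0.3 equiv), t-BuOOH (2 equiv), CH2Cl2, 0 °C → rt
Reagents that add atoms: tert-butyl hydroperoxide, CC(C)(C)OO
Why: SeO2-catalysed allylic hydroxylation (ene reaction then [2,3]-sigmatropic shift) that can only use the C7 methylene group because abstraction of the ring-fusion hydrogen would need a ring-fusion cyclobutene, and the new carbinol center is irrelevant since it becomes the aldehyde carbon in step 4.

**Step 4**
Reactants: 5 5-isopropyl-8-methylidenespiro[bicyclo[4.2.0]octane-2,2'-oxiran]-7-ol
Product: 7 cis-fused 3-hydroxy-4-isopropylhexahydrospiro[2-benzofuran-7,2'-oxiran]-1(3H)-one (hydroxy-lactone form of the cis acid–aldehyde), via hydroxycyclobutanone 6 (not isolated)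
Conditions: O3, CH2Cl2/MeOH, −78 °C, then Me2S; then NaIO4 (1.5 equiv), THF/pH 7 buffer, 0 °C → rt
Reagents that add atoms: ozone, [O-][O+]=O; sodium periodate, [Na+].[O-]I(=O)(=O)=O
Why: Ozonolysis of the 1,1-disubstituted alkene gives the α-hydroxy cyclobutanone, whose periodate cleavage turns the ketone carbon (on the former α-carbon of the enone) into the carboxylic acid and the carbinol carbon into the aldehyde, and these close to the cis-fused hydroxy-lactone without touching a ring stereocenter.

**Step 5**
Reactants: 8 allyl diethylphosphonoacetate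
Product: 10 allyl 2-(diethoxyphosphoryl)prop-2-enoate, via hydroxymethyl adduct 9 (not isolated)
Conditions: (CH2O)n (1.5 equiv), piperidine (10 mol %), toluene, 90 °C; then TsOH·H2O (5 mol %), reflux, Dean–Stark
Reagents that add atoms: paraformaldehyde (formaldehyde unit), C=O
Why: Knoevenagel-type hydroxymethylation of the phosphonoacetate by formaldehyde followed by acid-catalysed dehydration gives the 2-phosphonoacrylate, and no stereocenter is involved.

**Step 6**
Reactants: 7 cis-fused hydroxy-lactone; 10 allyl 2-(diethoxyphosphoryl)prop-2-enoate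
Product: 11 allyl cis-fused 6-isopropyl-1-oxo-3,5a,6,7,8,9a-hexahydro-1H-spiro[2-benzoxepine-9,2'-oxirane]-4-carboxylate
Conditions: Cs2CO3 (1.5 equiv), 10 (1.3 equiv), MeCN, 0 → 40 °C
Reagents that add atoms: none
Why: Proposed new method: under Cs2CO3 the hydroxy-lactone opens to the carboxylate aldehyde, the carboxylate adds reversibly to the doubly activated alkene of 10 (oxa-Michael) and the phosphonate carbanion so formed sits next to the aldehyde and closes the seven-membered ring by an irreversible intramolecular Horner–Wadsworth–Emmons olefination that can only give the ring-cis alkene (ester trans to the cyclohexane carbon), with no new stereocenter and with the cis ring fusion kept; the closest known reaction type is the tandem hetero-Michael/intramolecular HWE annulation of 2-phosphonoacrylates with salicylaldehydes or α-hydroxy ketones to six- and five-membered rings.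

**Step 7**
Reactants: 11 lactone epoxide allyl ester
Product: 13 (2E)-2-(hydroxymethyl)-3-[(1S,6S)-3-(hydroxymethyl)-6-isopropylcyclohex-2-en-1-yl]prop-2-enoic acid, via dilithium dicarboxylate 12 (not isolated)
Conditions: LiOH (2.2 equiv), THF/H2O, 0 °C → rt; then 4CzIPN (2 mol %), 2,4,6-triisopropylbenzenethiol (20 mol %), MeCN/H2O, 450 nm LEDs, rt; 1 M HCl to pH 3
Reagents that add atoms: lithium hydroxide, [Li+].[OH-]
Why: Proposed new method: after saponification of the lactone and the allyl ester the excited photocatalyst oxidises the alkyl carboxylate (the conjugated carboxylate would give a vinyl radical and does not decarboxylate), loss of CO2 gives a secondary radical next to the spiro-epoxide that opens within nanoseconds by C–O scission to the ring C=C and an alkoxy radical, which takes a hydrogen atom from the thiol while the thiyl radical is reduced by the reduced photocatalyst, so the cyclohexene double bond and the allylic CH2OH of the acyl half are formed regiospecifically with the two remaining stereocenters untouched; the closest known reaction types are the photoredox hydrodecarboxylation of carboxylates with thiol co-catalysts and the tin hydride-mediated opening of oxiranylcarbinyl radicals to allylic alcohols.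

**Step 8**
Reactants: 11 lactone epoxide allyl ester; 13 acyl-half acid
Product: 14 allyl ester of the target
Conditions: 13 (1.3 equiv), Cs2CO3 (0.3 equiv), DMF, 60 °C
Reagents that add atoms: none
Why: Base-catalysed addition of a carboxylic acid to a 2,2-disubstituted epoxide, an SN2 opening at the unsubstituted CH2 carbon by the carboxylate (the free hydroxyls of 13 are far less nucleophilic and the excess acid protonates the tertiary alkoxide at once), which leaves the C–O bond of the quaternary center intact so that its configuration from step 2 is kept.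

**Step 9**
Reactants: 14 allyl ester of the target
Product: 15 target CNP0361406.4
Conditions: Pd(PPh3)4 (5 mol %), N-methylaniline (3 equiv), THF, 0 °C → rt
Reagents that add atoms: none
Why: Tsuji–Trost deallylation with zerovalent palladium and a soft, weakly basic amine scavenger removes only the unsubstituted allyl ester under neutral conditions and leaves the lactone, the inter-fragment ester and all stereocenters untouched.

**Compound list**
1 | (S)-cryptone, (4S)-4-(propan-2-yl)cyclohex-2-en-1-one | CC(C)[C@@H]1CCC(=O)C=C1 | starting material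
2 | allene (propa-1,2-diene) | C=C=C | starting material
3 | cis-fused 5-isopropyl-8-methylidenebicyclo[4.2.0]octan-2-one; H-1, H-6 and isopropyl on one face, four-membered ring on the other | CC(C)[C@@H]1CCC(=O)[C@H]2C(=C)C[C@@H]12 | intermediate
4 | 5-isopropyl-8-methylidenespiro[bicyclo[4.2.0]octane-2,2'-oxirane]; epoxide O on the face of the four-membered ring, epoxide CH2 on the isopropyl face | CC(C)[C@@H]1CC[C@]3(CO3)[C@H]2C(=C)C[C@@H]12 | intermediate
5 | 5-isopropyl-8-methylidenespiro[bicyclo[4.2.0]octane-2,2'-oxiran]-7-ol (C7 epimers) | CC(C)[C@@H]1CC[C@]3(CO3)[C@H]2C(=C)C(O)[C@@H]12 | intermediate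
6 | 7-hydroxy-5-isopropylspiro[bicyclo[4.2.0]octane-2,2'-oxiran]-8-one (C7 epimers) | CC(C)[C@@H]1CC[C@]3(CO3)[C@H]2C(=O)C(O)[C@@H]12 | intermediate
7 | cis-fused 3-hydroxy-4-isopropylhexahydrospiro[2-benzofuran-7,2'-oxiran]-1(3H)-one (lactol epimers; epoxide O cis to C1; ring-chain tautomer of the cis acid–aldehyde) | CC(C)[C@@H]1CC[C@]3(CO3)[C@H]2C(=O)OC(O)[C@@H]12 | intermediate
8 | allyl diethylphosphonoacetate, prop-2-enyl 2-(diethoxyphosphoryl)acetate | CCOP(=O)(OCC)CC(=O)OCC=C | starting material
9 | allyl 2-(diethoxyphosphoryl)-3-hydroxypropanoate (racemic) | CCOP(=O)(OCC)C(CO)C(=O)OCC=C | intermediate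
10 | allyl 2-(diethoxyphosphoryl)prop-2-enoate | CCOP(=O)(OCC)C(=C)C(=O)OCC=C | intermediate
11 | allyl cis-fused 6-isopropyl-1-oxo-3,5a,6,7,8,9a-hexahydro-1H-spiro[2-benzoxepine-9,2'-oxirane]-4-carboxylate; H-5a, H-9a and isopropyl on one face, epoxide O cis to C1 | CC(C)[C@@H]1CC[C@]3(CO3)[C@H]2C(=O)OCC(C(=O)OCC=C)=C[C@@H]12 | intermediate
12 | dilithium (4,5-cis; 5,6-trans) 5-[(1E)-2-carboxylato-3-hydroxyprop-1-en-1-yl]-6-isopropyl-1-oxaspiro[2.5]octane-4-carboxylate | CC(C)[C@@H]1CC[C@]3(CO3)[C@@H](C(=O)[O-])[C@H]1/C=C(\CO)C(=O)[O-].[Li+].[Li+] | intermediate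
13 | (2E)-2-(hydroxymethyl)-3-[(1S,6S)-3-(hydroxymethyl)-6-isopropylcyclohex-2-en-1-yl]prop-2-enoic acid | CC(C)[C@@H]1CCC(CO)=C[C@H]1/C=C(\CO)C(=O)O | intermediate
14 | allyl (5aR,6S,9R,9aS)-9-hydroxy-9-({[(2E)-2-(hydroxymethyl)-3-[(1S,6S)-3-(hydroxymethyl)-6-isopropylcyclohex-2-en-1-yl]prop-2-enoyl]oxy}methyl)-6-isopropyl-1-oxo-1,3,5a,6,7,8,9,9a-octahydro-2-benzoxepine-4-carboxylate | CC(C)[C@@H]1CC[C@](O)(COC(=O)/C(=C/[C@@H]2C=C(CO)CC[C@H]2C(C)C)CO)[C@H]2C(=O)OCC(C(=O)OCC=C)=C[C@@H]12 | intermediate
15 | CNP0361406.4, the free 4-carboxylic acid of 14 | CC(C)[C@@H]1CC[C@](O)(COC(=O)/C(=C/[C@@H]2C=C(CO)CC[C@H]2C(C)C)CO)[C@H]2C(=O)OCC(C(=O)O)=C[C@@H]12 | target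

**Step count**
Total: 9 steps. Longest linear sequence: 8 steps (1 → 3 → 4 → 5 → 7 → 11 → 13 → 14 → 15); step 5 is a one-step side branch.

**Steps most likely to fail**

Step 3 (allylic hydroxylation). The ene step has to pass through a cyclobutene-type allylseleninic acid, the spiro-epoxide is acid-sensitive, and over-oxidation to the enone is possible. The fallback sets out from 4 and comes back at 7, adjusting the oxidation level after the alkene is cleaved. Ozonolysis of 4 (O3, then Me2S) gives the cyclobutanone 5-isopropylspiro[bicyclo[4.2.0]octane-2,2'-oxiran]-8-one F1. Kinetic enolisation with KN(SiMe3)2 and TBSCl at −78 °C can only go toward the CH2 group and gives the silyl enol ether 8-(tert-butyldimethylsilyloxy)-5-isopropylspiro[bicyclo[4.2.0]oct-7-ene-2,2'-oxirane] F2. A second ozonolysis cleaves the enol ether to the silyl ester aldehyde tert-butyldimethylsilyl (4,5-cis; 5,6-trans) 5-formyl-6-isopropyl-1-oxaspiro[2.5]octane-4-carboxylate F3, which hydrolyses on aqueous work-up and closes to 7.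

Step 6 (proposed tandem oxa-Michael/HWE). The carboxylate is a weak Michael donor and 10 can oligomerise under base. The fallback uses known chemistry, sets out from 7 and comes back at 11, forming the C=C bond first and the lactone C–O bond second. The hydroxymethyl phosphonate 9 is isolated by stopping step 5 before the dehydration. Its HWE olefination with 7 (K2CO3, THF/H2O), a known reaction of 2-(hydroxymethyl)phosphonoacetates, gives the seco hydroxy acid (4,5-cis; 5,6-trans) 5-[(1E)-3-hydroxy-2-(prop-2-enyloxycarbonyl)prop-1-en-1-yl]-6-isopropyl-1-oxaspiro[2.5]octane-4-carboxylic acid F4. Only this alkene isomer has the CH2OH cis to the ring, and it is lactonised with 2-methyl-6-nitrobenzoic anhydride and DMAP at high dilution to 11.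

Step 7 (proposed photocatalytic decarboxylative epoxide opening). The risks are selectivity between the two carboxylates, thiolate attack on the epoxide and side reactions of the alkoxy radical. The fallback uses known chemistry, sets out from 1 and comes back at 13, building the acyl half directly instead of cutting it out of 11.
- CH2=CHMgBr with catalytic CuBr·SMe2 adds to 1 anti to the isopropyl group, and the enolate is trapped with PhNTf2 to give trans-3-ethenyl-4-isopropylcyclohex-1-en-1-yl trifluoromethanesulfonate F5.
- Ozonolysis at −78 °C (Me2S work-up) cleaves only the vinyl group, because the enol triflate alkene is electron-poor, and gives trans-3-formyl-4-isopropylcyclohex-1-en-1-yl trifluoromethanesulfonate F6.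
- Stille coupling with Bu3SnCH2OH (Pd(PPh3)4, LiCl, dioxane) gives trans-3-(hydroxymethyl)-6-isopropylcyclohex-2-ene-1-carbaldehyde F7.
- HWE olefination with 9 (K2CO3, THF/H2O) gives the allyl ester of 13, prop-2-enyl (2E)-2-(hydroxymethyl)-3-[(1S,6S)-3-(hydroxymethyl)-6-isopropylcyclohex-2-en-1-yl]prop-2-enoate F8.
- Deallylation (Pd(PPh3)4, N-methylaniline) returns to 13.

**Further compounds**
F1 | step 3 | 5-isopropylspiro[bicyclo[4.2.0]octane-2,2'-oxiran]-8-one | CC(C)[C@@H]1CC[C@]3(CO3)[C@H]2C(=O)C[C@@H]12
F2 | step 3 | 8-(tert-butyldimethylsilyloxy)-5-isopropylspiro[bicyclo[4.2.0]oct-7-ene-2,2'-oxirane] | CC(C)[C@@H]1CC[C@]3(CO3)[C@H]2C(O[Si](C)(C)C(C)(C)C)=C[C@@H]12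
F3 | step 3 | tert-butyldimethylsilyl (4,5-cis; 5,6-trans) 5-formyl-6-isopropyl-1-oxaspiro[2.5]octane-4-carboxylate | CC(C)[C@@H]1CC[C@]3(CO3)[C@@H](C(=O)O[Si](C)(C)C(C)(C)C)[C@H]1C=O
F4 | step 6 | (4,5-cis; 5,6-trans) 5-[(1E)-3-hydroxy-2-(prop-2-enyloxycarbonyl)prop-1-en-1-yl]-6-isopropyl-1-oxaspiro[2.5]octane-4-carboxylic acid | CC(C)[C@@H]1CC[C@]3(CO3)[C@@H](C(=O)O)[C@H]1/C=C(\CO)C(=O)OCC=C
F5 | step 7 | trans-3-ethenyl-4-isopropylcyclohex-1-en-1-yl trifluoromethanesulfonate | CC(C)[C@@H]1CCC(OS(=O)(=O)C(F)(F)F)=C[C@H]1C=C
F6 | step 7 | trans-3-formyl-4-isopropylcyclohex-1-en-1-yl trifluoromethanesulfonate | CC(C)[C@@H]1CCC(OS(=O)(=O)C(F)(F)F)=C[C@H]1C=O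
F7 | step 7 | trans-3-(hydroxymethyl)-6-isopropylcyclohex-2-ene-1-carbaldehyde | CC(C)[C@@H]1CCC(CO)=C[C@H]1C=O
F8 | step 7 | prop-2-enyl (2E)-2-(hydroxymethyl)-3-[(1S,6S)-3-(hydroxymethyl)-6-isopropylcyclohex-2-en-1-yl]prop-2-enoate | CC(C)[C@@H]1CCC(CO)=C[C@H]1/C=C(\CO)C(=O)OCC=C
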